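The numbers in the tables come from a simulation for substances that don't exist, noise included.

By amount, the starting material stands far above the rest: 12 mM against 6.0 µM of enzyme and 4.2 µM of added ligand, and the questions change the charge of enzyme.

| setting | violet | flask |
|---|---|---|
| starting material | 12 mM | 12 mM |
| enzyme | 6 µM | 6.0 µM |
| added ligand | 2.1 µM | 4.2 µM |
| remark | run made earlier |  |

violet run (percent of the starting material charged)

| time / s | product / % | starting material / % |
|---|---|---|
| 10.0 | 3.7 | 96.8 |
| 20.0 | 6.6 | 93.7 |
| 40.0 | 12.6 | 87.4 |
| 50.0 | 16.4 | 83.2 |

(each reading ± 0.3 percentage points)

* factor on the rate of making product when 20 % of the starting material are converted if enzyme is charged twice over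
* factor on the rate when 20 % of the starting material are converted if enzyme is charged at 0.60 µM instead

- the analysis behind the earlier runs scatters by 0.3 percentage points, standard deviation
- no earlier run changes the charge of enzyme; that part of a forecast is a guess
- no earlier run changes the charge of added ligand; that part of a forecast is a guess

In the violet run the fraction converted per unit time reads 0.198 min⁻¹ up to 20.0 s and 0.197 min⁻¹ up to 50.0 s, a straight line within the scatter. So we take the rate at 20 % conversion to go in proportion to the enzyme at work, and no earlier run shows what added ligand does to that amount.

We fold the charges into one number: 0.700 is the ligand load, the added ligand charged per enzyme charged. If each ligand tied up one enzyme tightly, the share left working in the flask is one minus the load; if it tied up none, the share is one.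

Doubled enzyme: load 0.350; factor 2 with no tying, 4.33 with tight tying.

Enzyme at 0.60 µM: load 7.00; factor 0.100 with no tying, and with tight tying none is left working, as ligand exceeds enzyme.

One number was not enough: the load gives the ceiling of the tying, not its strength, so our reckoning stays at these two brackets.

The forecast gives 2 and 0.1, from “The plain expectation is rate proportional to enzyme”.

The flask's factors come out at 2.19 and 0.0870, inside our brackets.

starting material + enzyme → product + enzyme, rate k1*[starting material]*[enzyme]/(1 + ([starting material]/Km1) + ([starting material]/Ksi1)^2) (12.0 mM, 1.00 mM, k = 78000 L mol⁻¹ s⁻¹); enzyme + added ligand ⇌ idle complex (K = 1.10 × 10⁵ L mol⁻¹, k = 1800 L mol⁻¹ s⁻¹) At 3.00 min the flask holds 23.4 % of its enzyme as idle complex, an off-cycle form, below the load; divided by the load, that is 33.4 % of the added ligand, with 66.6 % of it free. Per enzyme charged, and against the flask at load 0.700, the rate stands at 1.09 at load 0.350 and at 0.870 at load 7.00.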